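**Retrosynthetic overview**

1. The target (R at C2' of the pentadecyl chain, numbered from the ring) comes from Teuber oxidation of (2R)-1-(2-hydroxy-3-methoxyphenyl)pentadecan-2-yl acetate, whose phenol is unmasked from a benzyl ether.
2. Key disconnection: the C2'–C3' bond between the acetoxy-bearing carbon and the first CH2 of the tridecyl tail. The precursors are a racemic 1-bromo-2-arylethyl acetate and 1-tridecene, joined by a nickel-hydride enantioconvergent alkyl–alkyl coupling that makes the bond, the stereocentre and the acetate in one operation.
3. The bromo acetate comes from the arylacetaldehyde and acetyl bromide; the aldehyde comes from ozonolysis of O-benzylated 2-allyl-6-methoxyphenol.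
4. Enabling feature: the acetoxy group on side-chain carbon C2'. Its ether oxygen makes C2' an easily formed α-oxy bromide and radical, and its carbonyl oxygen can bind nickel, so the target's own ester is the activating and directing group and is never removed.
5. Rings: none is formed. The only ring, the six-membered carbocycle, is bought as the benzene ring of the starting phenol and oxidised in the last step to the 2-methoxy-1,4-benzoquinone (carbonyls at C1 and C4).

Key step: step 3

The enantiomer of the bis(oxazoline) ligand that delivers the R acetate in step 3 is chosen by a trial run; the two are equally available.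

**Route**

Step 1
Reactants: 1 2-allyl-6-methoxyphenol
Product: 2 1-allyl-2-(benzyloxy)-3-methoxybenzene
Conditions: BnBr, K2CO3, DMF, rt
Reagents that add atoms: benzyl bromide, BrCc1ccccc1
Why: Williamson etherification of the phenoxide with a benzylic bromide is reliable, and the benzyl ether masks the phenol, which would otherwise close a lactol with the aldehyde of step 2 and consume acetyl bromide in step 3, until neutral hydrogenolysis.

Step 2
Reactants: 2 1-allyl-2-(benzyloxy)-3-methoxybenzene
Product: 4 2-[2-(benzyloxy)-3-methoxyphenyl]acetaldehyde, via secondary ozonide 3 (not isolated)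
Conditions: O3, CH2Cl2, −78 °C (Sudan Red 7B end-point); then PPh3, −78 °C → rt; crude aldehyde used at once
Reagents that add atoms: ozone, [O-][O+]=O
Why: Ozonolysis with reductive work-up should cleave the isolated terminal olefin much faster than ozone attacks the dialkoxyarene when dosing stops at the indicator end-point, and triphenylphosphine reduces the ozonide under neutral conditions that spare the enolisable arylacetaldehyde.

Step 3
Reactants: 4 2-[2-(benzyloxy)-3-methoxyphenyl]acetaldehyde; 5 1-tridecene
Product: 7 (2R)-1-[2-(benzyloxy)-3-methoxyphenyl]pentadecan-2-yl acetate, via racemic bromo acetate 6 (not isolated)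
Conditions: AcBr (1.0 equiv), CH2Cl2, 0 °C → rt, then volatiles removed; then 5 (1.5 equiv), NiBr2·glyme (10 mol %), Ph-BOX [2,2'-(propane-2,2-diyl)bis(4-phenyl-4,5-dihydrooxazole)] (12 mol %, enantiomer as required for the R acetate), (EtO)2MeSiH (2 equiv), K3PO4·H2O (2 equiv), iPr2O/DMA, 0 °C → rt
Reagents that add atoms: acetyl bromide, CC(=O)Br
Why: Acetyl bromide adds across the aldehyde C=O to give the racemic 1-bromoalkyl acetate 6; the nickel dibromide/bis(oxazoline) complex is converted by the hydrosilane and phosphate into a chiral nickel hydride that inserts 1-tridecene in the anti-Markovnikov sense, monovalent nickel abstracts bromine from 6 to give the planar α-acetoxyalkyl radical, and capture of this radical by the chiral tridecylnickel followed by reductive elimination from trivalent nickel forms the C2'–C3' bond. The closest known reaction type is the nickel-hydride enantioconvergent hydroalkylation of terminal olefins with racemic 1-bromoalkyl carboxylates generated from an aldehyde and an acyl bromide, a four-component assembly of esters of dialkyl carbinols. No ring is closed. The new stereocentre C2' is set under catalyst control: both enantiomers of 6 converge on the same prochiral radical, and the ligand-bound nickel, to which the acetate carbonyl can chelate, decides the face that receives the tridecyl group. The step needs linear hydrometalation without chain-walking, which the unbranched terminal olefin secures; it needs cross-coupling to outrun hydrodebromination and loss of HBr to the enol acetate, which the low temperature and the heterogeneous mild base favour; and it needs the aryl ethers to stay inert, which they should be toward these nickel species at this temperature.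

Step 4
Reactants: 7 (2R)-1-[2-(benzyloxy)-3-methoxyphenyl]pentadecan-2-yl acetate
Product: 8 (2R)-1-(2-hydroxy-3-methoxyphenyl)pentadecan-2-yl acetate
Conditions: H2 (1 atm), 10 % Pd/C, EtOAc, rt
Reagents that add atoms: none
Why: Heterogeneous hydrogenolysis should cleave the benzylic C–O bond of the aryl benzyl ether under neutral conditions that leave the secondary acetate, the methyl ether and the stereocentre untouched.

Step 5
Reactants: 8 (2R)-1-(2-hydroxy-3-methoxyphenyl)pentadecan-2-yl acetate
Product: 9 2-[(2R)-2-acetoxypentadecyl]-6-methoxy-1,4-benzoquinone
Conditions: (KSO3)2NO (2.5 equiv), aq. KH2PO4 (pH 6), acetone/H2O, rt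
Reagents that add atoms: potassium nitrosodisulfonate, [K+].[K+].[O]N(S(=O)(=O)[O-])S(=O)(=O)[O-]
Why: In the Teuber oxidation one nitroxyl radical abstracts the phenolic hydrogen and a second couples at the free carbon para to the hydroxyl, so that loss of imidodisulfate should give the 2-methoxy-6-alkyl-1,4-benzoquinone while the buffered, near-neutral medium spares the acetate and the stereocentre.

**Compound list**

1 | 2-allyl-6-methoxyphenol | C=CCc1cccc(OC)c1O | starting material
2 | 1-allyl-2-(benzyloxy)-3-methoxybenzene | C=CCc1cccc(OC)c1OCc2ccccc2 | intermediate
3 | 3-[2-(benzyloxy)-3-methoxybenzyl]-1,2,4-trioxolane (secondary ozonide, racemic) | C1OOC(Cc2cccc(OC)c2OCc3ccccc3)O1 | intermediate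
4 | 2-[2-(benzyloxy)-3-methoxyphenyl]acetaldehyde | O=CCc1cccc(OC)c1OCc2ccccc2 | intermediate
5 | 1-tridecene | C=CCCCCCCCCCCC | starting material
6 | rac-1-bromo-2-[2-(benzyloxy)-3-methoxyphenyl]ethyl acetate | CC(=O)OC(Br)Cc1cccc(OC)c1OCc2ccccc2 | intermediate
7 | (2R)-1-[2-(benzyloxy)-3-methoxyphenyl]pentadecan-2-yl acetate | CCCCCCCCCCCCC[C@H](Cc1cccc(OC)c1OCc2ccccc2)OC(C)=O | intermediate
8 | (2R)-1-(2-hydroxy-3-methoxyphenyl)pentadecan-2-yl acetate | CCCCCCCCCCCCC[C@H](Cc1cccc(OC)c1O)OC(C)=O | intermediate
9 | 2-[(2R)-2-acetoxypentadecyl]-6-methoxy-1,4-benzoquinone | CCCCCCCCCCCCC[C@H](CC1=CC(=O)C=C(OC)C1=O)OC(C)=O | target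

**Step count**

Total steps: 5. Longest linear sequence: 5 steps (1 → 2 → 4 → 7 → 8 → 9); 1-tridecene 5 enters at step 3.

**Steps most likely to fail**

Step 3. The bromo acetate may lose HBr to the conjugated enol acetate, or the radical may be reduced, faster than it is captured by the alkylnickel. Face discrimination may also be poor because the radical carries two CH2-type substituents. The fallback forms the same C2'–C3' bond by catalyst-controlled carbonyl addition and sets out from aldehyde 4 and olefin 5. Olefin 5 is hydroborated with Et2BH to diethyl(tridecyl)borane F1. Boron–zinc exchange with neat Et2Zn, with removal of the volatile borane, should give ditridecylzinc F2. Addition of F2 to 4 with Ti(OiPr)4 and (1S,2S)-1,2-bis(trifluoromethanesulfonamido)cyclohexane (toluene, −20 °C, work-up with 1 M HCl) should give (2R)-1-[2-(benzyloxy)-3-methoxyphenyl]pentadecan-2-ol F3. The ligand antipode is chosen by analogy with additions to other aliphatic aldehydes and is switched if a trial shows the opposite sense. Acetylation (Ac2O, pyridine, DMAP cat., CH2Cl2) comes back to the route at 7.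

Step 2. Ozone may over-oxidise the electron-rich ring or the benzylic ether CH2, and the arylacetaldehyde may undergo aldol self-condensation or air oxidation during work-up. The fallback sets out from 2 and avoids ozone. Dihydroxylation (K2OsO4·2H2O cat., NMO, acetone/H2O, rt) should give the stable, storable rac-3-[2-(benzyloxy)-3-methoxyphenyl]propane-1,2-diol F4. Glycol cleavage (NaIO4 on silica gel, CH2Cl2, rt) releases the aldehyde under neutral conditions just before use and comes back to the route at 4.

Step 5. The radical oxidation may be unselective, through oxidative coupling of the phenoxyl radical or attack at the methoxy-bearing ortho carbon. The lipophilic phenol may also transfer too slowly into the aqueous oxidant, leaving conversion incomplete. The fallback installs nitrogen at the para carbon by ionic chemistry and sets out from 8. Azo coupling with PhN2BF4 (pyridine/THF, 0 °C) should give (2R)-1-{2-hydroxy-3-methoxy-5-[(E)-phenyldiazenyl]phenyl}pentadecan-2-yl acetate F5. Reductive cleavage (Na2S2O4, THF/H2O, 45 °C) should give (2R)-1-(5-amino-2-hydroxy-3-methoxyphenyl)pentadecan-2-yl acetate F6. Oxidation with hydrolysis of the quinone imine (FeCl3, aq. HCl/THF, rt) comes back to the route at 9.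

Further compounds
F1 | step 3 | diethyl(tridecyl)borane | CCCCCCCCCCCCCB(CC)CC
F2 | step 3 | ditridecylzinc | CCCCCCCCCCCCC[Zn]CCCCCCCCCCCCC
F3 | step 3 | (2R)-1-[2-(benzyloxy)-3-methoxyphenyl]pentadecan-2-ol | CCCCCCCCCCCCC[C@H](Cc1cccc(OC)c1OCc2ccccc2)O
F4 | step 2 | rac-3-[2-(benzyloxy)-3-methoxyphenyl]propane-1,2-diol | OCC(O)Cc1cccc(OC)c1OCc2ccccc2
F5 | step 5 | (2R)-1-{2-hydroxy-3-methoxy-5-[(E)-phenyldiazenyl]phenyl}pentadecan-2-yl acetate | CCCCCCCCCCCCC[C@H](Cc1cc(/N=N/c2ccccc2)cc(OC)c1O)OC(C)=O
F6 | step 5 | (2R)-1-(5-amino-2-hydroxy-3-methoxyphenyl)pentadecan-2-yl acetate | CCCCCCCCCCCCC[C@H](Cc1cc(N)cc(OC)c1O)OC(C)=O
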